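Everything rests on cutting ring C of the flavanone unit at the O1–C8a bond. On ring A, C8a lies para to the aryloxy carbon C6, which sits between the C5 and C7 oxygens, so symmetric 4-bromo-2,6-dimethoxyphenol delivers ring A with bromine exactly at C8a. In one operation a copper-catalysed intramolecular O-arylation joins the oxygen of a preformed (S)-carbinol, the future C2, to C8a and closes ring C without ever breaking the C2–O bond, so the configuration installed by ketone transfer hydrogenation survives. The precursor is an open-chain syn-1,3-diol whose C4 end bears the ortho-bromo ring A, already ether-linked to benzyl-protected apigenin, and whose C2 end bears the 4-benzyloxyphenyl group.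

Key step: step 10

Remark: the only stereocentre of the target, C2 of the flavanone, is (S); the carbinol centre at the future C4 in 19 and 20 is temporary and is erased in step 11, and diketone 16 is written in the keto form although it should exist mainly as the chelated enol.
Remark: ring A of 19 is named with lowest locants (6-bromo-3-aryloxy-2,4-dimethoxyphenyl), the syn-diol 19 corresponds to the 2,4-trans flavan-4-ol 20, and the (S)-carbinol requires the (S,S) enantiomer of the TsDPEN catalyst.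

Step 1
Reactants: 1 2',4',6'-trihydroxyacetophenone
Product: 3 1-[2,4-bis(benzyloxy)-6-hydroxyphenyl]ethan-1-one, via 4'-O-benzyl ether 2 (not isolated)
Conditions: BnBr (2.1 equiv), K2CO3 (2.2 equiv), DMF, 0 °C → rt
Reagents that add atoms: benzyl bromide, BrCc1ccccc1
Why: Williamson etherification in which the para and one ortho phenoxide are alkylated while the remaining ortho hydroxyl, hydrogen-bonded to the acetyl carbonyl, is much less nucleophilic and stays free for the later chromone closure.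

Step 2
Reactants: 3 1-[2,4-bis(benzyloxy)-6-hydroxyphenyl]ethan-1-one; 4 4-fluorobenzaldehyde
Product: 6 (E)-1-[2,4-bis(benzyloxy)-6-hydroxyphenyl]-3-(4-fluorophenyl)prop-2-en-1-one, via aldol adduct 5 (not isolated)
Conditions: KOH (50% aq., 5 equiv), EtOH/THF, rt; then 1 M HCl
Reagents that add atoms: none
Why: Claisen–Schmidt condensation in which the acetophenone enolate adds to the non-enolisable aldehyde and the aldol adduct loses water by an E1cB pathway to give the conjugated (E)-enone.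

Step 3
Reactants: 6 (E)-1-[2,4-bis(benzyloxy)-6-hydroxyphenyl]-3-(4-fluorophenyl)prop-2-en-1-one
Product: 8 5,7-bis(benzyloxy)-2-(4-fluorophenyl)-4H-chromen-4-one, via racemic flavanone 7 (not isolated)
Conditions: I2 (10 mol %), DMSO, 130 °C
Reagents that add atoms: none
Why: Iodine/DMSO oxidative cyclisation of a 2'-hydroxychalcone, in which oxa-Michael closure is followed by α-iodination and loss of HI while DMSO regenerates iodine, under conditions that should leave the benzyl ethers and the aryl fluoride untouched.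

Step 4
Reactants: 9 4-bromo-2,6-dimethoxyphenol
Product: 11 6-bromo-3-hydroxy-2,4-dimethoxybenzaldehyde, via α-chloro ether 10 (not isolated)
Conditions: Cl2CHOMe (1.5 equiv), TiCl4 (3 equiv), CH2Cl2, 0 °C → rt; then ice/1 M HCl
Reagents that add atoms: dichloromethyl methyl ether, COC(Cl)Cl; water, O
Why: Rieche formylation (electrophilic aromatic substitution) in which the two free ring positions are equivalent, each ortho to one methoxy group and para to the other, so the electrophile can only enter next to bromine and aqueous work-up hydrolyses the chloro ether to the aldehyde.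

Step 5
Reactants: 11 6-bromo-3-hydroxy-2,4-dimethoxybenzaldehyde; 8 5,7-bis(benzyloxy)-2-(4-fluorophenyl)-4H-chromen-4-one
Product: 12 3-[4-(5,7-bis(benzyloxy)-4-oxo-4H-chromen-2-yl)phenoxy]-6-bromo-2,4-dimethoxybenzaldehyde
Conditions: Cs2CO3 (1.5 equiv), DMSO, 110 °C
Reagents that add atoms: none
Why: Nucleophilic aromatic substitution by addition–elimination, in which the caesium phenoxide of 11 attacks C4' of the fluoroflavone, the negative charge is delocalised through C2=C3 into the C4 carbonyl and fluoride leaves, while the unactivated aryl bromide and the non-enolisable aldehyde are spectators.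

Step 6
Reactants: 13 4'-(benzyloxy)acetophenone; 12 3-[4-(5,7-bis(benzyloxy)-4-oxo-4H-chromen-2-yl)phenoxy]-6-bromo-2,4-dimethoxybenzaldehyde
Product: 15 rac-3-{3-[4-(5,7-bis(benzyloxy)-4-oxo-4H-chromen-2-yl)phenoxy]-6-bromo-2,4-dimethoxyphenyl}-1-[4-(benzyloxy)phenyl]-3-hydroxypropan-1-one, via lithium enolate 14 (not isolated)
Conditions: LDA (1.1 equiv), THF, −78 °C; then 12 in THF, −78 °C; AcOH quench at −78 °C
Reagents that add atoms: none
Why: Directed aldol addition in which the preformed lithium enolate should add to the only aldehyde far faster than to the vinylogous-ester carbonyl or C2 of the chromone, the cold acidic quench preventing retro-aldol and dehydration, and the new carbinol centre is left racemic on purpose because step 7 oxidises it.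

Step 7
Reactants: 15 rac-3-{3-[4-(5,7-bis(benzyloxy)-4-oxo-4H-chromen-2-yl)phenoxy]-6-bromo-2,4-dimethoxyphenyl}-1-[4-(benzyloxy)phenyl]-3-hydroxypropan-1-one
Product: 16 1-{3-[4-(5,7-bis(benzyloxy)-4-oxo-4H-chromen-2-yl)phenoxy]-6-bromo-2,4-dimethoxyphenyl}-3-[4-(benzyloxy)phenyl]propane-1,3-dione
Conditions: IBX (3 equiv), EtOAc, 77 °C
Reagents that add atoms: none
Why: IBX oxidation of a β-hydroxy ketone, a hypervalent-iodine alcohol oxidation that should stop at the 1,3-diketone (stabilised as its chelated enol) and spare the ethers, the aryl bromide and the chromone.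

Step 8
Reactants: 16 1-{3-[4-(5,7-bis(benzyloxy)-4-oxo-4H-chromen-2-yl)phenoxy]-6-bromo-2,4-dimethoxyphenyl}-3-[4-(benzyloxy)phenyl]propane-1,3-dione
Product: 17 (S)-1-{3-[4-(5,7-bis(benzyloxy)-4-oxo-4H-chromen-2-yl)phenoxy]-6-bromo-2,4-dimethoxyphenyl}-3-[4-(benzyloxy)phenyl]-3-hydroxypropan-1-one
Conditions: RuCl[(S,S)-TsDPEN](p-cymene) (2 mol %), HCO2H/Et3N (5:2), CH2Cl2, 30 °C
Reagents that add atoms: none
Why: Noyori-type asymmetric transfer hydrogenation in which the ruthenium hydride/NH pair reduces the unhindered 4-benzyloxyphenyl ketone through the six-membered outer-sphere transition state, the (S,S) ligand orienting the aryl group by a CH–π contact so that hydride is delivered to the face giving the (S)-carbinol, while the other carbonyl, twisted and shielded by the ortho bromine and ortho methoxy group, should not be reduced.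

Step 9
Reactants: 17 (S)-1-{3-[4-(5,7-bis(benzyloxy)-4-oxo-4H-chromen-2-yl)phenoxy]-6-bromo-2,4-dimethoxyphenyl}-3-[4-(benzyloxy)phenyl]-3-hydroxypropan-1-one
Product: 19 (1R,3S)-1-{3-[4-(5,7-bis(benzyloxy)-4-oxo-4H-chromen-2-yl)phenoxy]-6-bromo-2,4-dimethoxyphenyl}-3-[4-(benzyloxy)phenyl]propane-1,3-diol, via diethylboron chelate 18 (not isolated)
Conditions: Et2BOMe (1.2 equiv), THF/MeOH (4:1), −78 °C; NaBH4 (1.5 equiv), −78 → −40 °C; then MeOH, evaporation (×3)
Reagents that add atoms: none
Why: Narasaka–Prasad reduction in which Et2BOMe locks the β-hydroxy ketone as a six-membered boron chelate and external hydride adds axially, so the existing (S)-carbinol induces the (1R) centre of the syn-diol, while borohydride at low temperature should leave the deactivated chromone carbonyl alone and any anti-diol would converge in step 11.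

Step 10
Reactants: 19 (1R,3S)-1-{3-[4-(5,7-bis(benzyloxy)-4-oxo-4H-chromen-2-yl)phenoxy]-6-bromo-2,4-dimethoxyphenyl}-3-[4-(benzyloxy)phenyl]propane-1,3-diol
Product: 20 (2S,4R)-6-[4-(5,7-bis(benzyloxy)-4-oxo-4H-chromen-2-yl)phenoxy]-2-[4-(benzyloxy)phenyl]-5,7-dimethoxychroman-4-ol
Conditions: CuI (10 mol %), 3,4,7,8-tetramethyl-1,10-phenanthroline (20 mol %), Cs2CO3 (2 equiv), toluene (0.02 M), 110 °C, argon
Reagents that add atoms: none
Why: This is an Ullmann-type C–O coupling in which Cs2CO3 and phenanthroline-ligated monovalent copper give a copper alkoxide of the C2 carbinol, which adds oxidatively to the neighbouring C–Br bond to form a seven-membered aryl(alkoxo) trivalent-copper cycle and then eliminates reductively to form O1–C8a. The closest known reaction is the CuI/phenanthroline-catalysed intramolecular etherification of aryl bromides by secondary alcohols that gives chromans, and the same ligand system is known to arylate secondary benzylic alcohols without loss of configuration. Ring C closes by a 6-exo ipso substitution of the tethered oxygen at the brominated carbon, and no new stereocentre arises. C2 stays (S) because its C–O bond, made in step 8, is never broken, and the C4 centre is a spectator. The step needs chemoselectivity between the two hydroxyls, which ring size secures because the C4 hydroxyl could only close a four-membered ring and dilution suppresses intermolecular arylation, and it needs a chain that cannot eliminate, which keeping C4 at the alcohol level secures because no ketone is present to open a retro-aldol or chalcone pathway. Only the brominated carbon can become C8a, so neither methoxy-bearing carbon of ring A competes.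

Step 11
Reactants: 20 (2S,4R)-6-[4-(5,7-bis(benzyloxy)-4-oxo-4H-chromen-2-yl)phenoxy]-2-[4-(benzyloxy)phenyl]-5,7-dimethoxychroman-4-ol
Product: 21 (S)-6-[4-(5,7-bis(benzyloxy)-4-oxo-4H-chromen-2-yl)phenoxy]-2-[4-(benzyloxy)phenyl]-5,7-dimethoxychroman-4-one
Conditions: Dess–Martin periodinane (1.5 equiv), CH2Cl2, 0 °C → rt
Reagents that add atoms: none
Why: Dess–Martin oxidation of the benzylic C4 carbinol to the chromanone under non-basic conditions, so the flavanone should not open to a chalcone and C2 keeps its (S) configuration.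

Step 12
Reactants: 21 (S)-6-[4-(5,7-bis(benzyloxy)-4-oxo-4H-chromen-2-yl)phenoxy]-2-[4-(benzyloxy)phenyl]-5,7-dimethoxychroman-4-one
Product: 23 (S)-6-[4-(5,7-dihydroxy-4-oxo-4H-chromen-2-yl)phenoxy]-5-hydroxy-2-(4-hydroxyphenyl)-7-methoxychroman-4-one, via tris-phenol 22 (not isolated)
Conditions: BCl3 (1 M in CH2Cl2, 10 equiv), C6HMe5 (10 equiv), CH2Cl2, −78 °C, then 0 °C; MeOH quench, aqueous work-up
Reagents that add atoms: none
Why: Lewis-acid ether cleavage in which BCl3 at −78 °C, with pentamethylbenzene as a non-basic benzyl-cation scavenger, should remove the three aryl benzyl ethers and, on warming to 0 °C, the boron chelate between the C4 carbonyl and the peri 5-methoxy oxygen should direct chloride to that methyl group alone, the unchelated 7-methoxy group, both diaryl ether bonds and C2 being left untouched.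

Compound list
1 | 2',4',6'-trihydroxyacetophenone | CC(=O)c1c(O)cc(O)cc1O | starting material
2 | 1-[4-(benzyloxy)-2,6-dihydroxyphenyl]ethan-1-one | CC(=O)c1c(O)cc(OCc2ccccc2)cc1O | intermediate (not isolated)
3 | 1-[2,4-bis(benzyloxy)-6-hydroxyphenyl]ethan-1-one | CC(=O)c1c(O)cc(OCc2ccccc2)cc1OCc1ccccc1 | intermediate
4 | 4-fluorobenzaldehyde | O=Cc1ccc(F)cc1 | starting material
5 | rac-1-[2,4-bis(benzyloxy)-6-hydroxyphenyl]-3-(4-fluorophenyl)-3-hydroxypropan-1-one | O=C(CC(O)c1ccc(F)cc1)c1c(O)cc(OCc2ccccc2)cc1OCc1ccccc1 | intermediate (not isolated)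
6 | (E)-1-[2,4-bis(benzyloxy)-6-hydroxyphenyl]-3-(4-fluorophenyl)prop-2-en-1-one | O=C(/C=C/c1ccc(F)cc1)c1c(O)cc(OCc2ccccc2)cc1OCc1ccccc1 | intermediate
7 | rac-5,7-bis(benzyloxy)-2-(4-fluorophenyl)chroman-4-one | O=C1CC(c2ccc(F)cc2)Oc2cc(OCc3ccccc3)cc(OCc3ccccc3)c21 | intermediate (not isolated)
8 | 5,7-bis(benzyloxy)-2-(4-fluorophenyl)-4H-chromen-4-one | O=c1cc(-c2ccc(F)cc2)oc2cc(OCc3ccccc3)cc(OCc3ccccc3)c12 | intermediate
9 | 4-bromo-2,6-dimethoxyphenol | COc1cc(Br)cc(OC)c1O | starting material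
10 | rac-4-bromo-3-[chloro(methoxy)methyl]-2,6-dimethoxyphenol | COC(Cl)c1c(Br)cc(OC)c(O)c1OC | intermediate (not isolated)
11 | 6-bromo-3-hydroxy-2,4-dimethoxybenzaldehyde | O=Cc1c(Br)cc(OC)c(O)c1OC | intermediate
12 | 3-[4-(5,7-bis(benzyloxy)-4-oxo-4H-chromen-2-yl)phenoxy]-6-bromo-2,4-dimethoxybenzaldehyde | O=Cc1c(Br)cc(OC)c(Oc2ccc(-c3cc(=O)c4c(OCc5ccccc5)cc(OCc5ccccc5)cc4o3)cc2)c1OC | intermediate
13 | 4'-(benzyloxy)acetophenone | CC(=O)c1ccc(OCc2ccccc2)cc1 | starting material
14 | lithium 1-[4-(benzyloxy)phenyl]ethen-1-olate | [Li+].[O-]C(=C)c1ccc(OCc2ccccc2)cc1 | intermediate (not isolated)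
15 | rac-3-{3-[4-(5,7-bis(benzyloxy)-4-oxo-4H-chromen-2-yl)phenoxy]-6-bromo-2,4-dimethoxyphenyl}-1-[4-(benzyloxy)phenyl]-3-hydroxypropan-1-one | O=C(CC(O)c1c(Br)cc(OC)c(Oc2ccc(-c3cc(=O)c4c(OCc5ccccc5)cc(OCc5ccccc5)cc4o3)cc2)c1OC)c1ccc(OCc2ccccc2)cc1 | intermediate
16 | 1-{3-[4-(5,7-bis(benzyloxy)-4-oxo-4H-chromen-2-yl)phenoxy]-6-bromo-2,4-dimethoxyphenyl}-3-[4-(benzyloxy)phenyl]propane-1,3-dione | O=C(CC(=O)c1c(Br)cc(OC)c(Oc2ccc(-c3cc(=O)c4c(OCc5ccccc5)cc(OCc5ccccc5)cc4o3)cc2)c1OC)c1ccc(OCc2ccccc2)cc1 | intermediate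
17 | (S)-1-{3-[4-(5,7-bis(benzyloxy)-4-oxo-4H-chromen-2-yl)phenoxy]-6-bromo-2,4-dimethoxyphenyl}-3-[4-(benzyloxy)phenyl]-3-hydroxypropan-1-one | O=C(C[C@@H](c1ccc(OCc2ccccc2)cc1)O)c1c(Br)cc(OC)c(Oc2ccc(-c3cc(=O)c4c(OCc5ccccc5)cc(OCc5ccccc5)cc4o3)cc2)c1OC | intermediate
18 | O-diethylboryl chelate of 17, (S)-configured | O=C(C[C@@H](c1ccc(OCc2ccccc2)cc1)OB(CC)CC)c1c(Br)cc(OC)c(Oc2ccc(-c3cc(=O)c4c(OCc5ccccc5)cc(OCc5ccccc5)cc4o3)cc2)c1OC | intermediate (not isolated)
19 | (1R,3S)-1-{3-[4-(5,7-bis(benzyloxy)-4-oxo-4H-chromen-2-yl)phenoxy]-6-bromo-2,4-dimethoxyphenyl}-3-[4-(benzyloxy)phenyl]propane-1,3-diol (syn) | O[C@@H](c1c(Br)cc(OC)c(Oc2ccc(-c3cc(=O)c4c(OCc5ccccc5)cc(OCc5ccccc5)cc4o3)cc2)c1OC)C[C@@H](c1ccc(OCc2ccccc2)cc1)O | intermediate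
20 | (2S,4R)-6-[4-(5,7-bis(benzyloxy)-4-oxo-4H-chromen-2-yl)phenoxy]-2-[4-(benzyloxy)phenyl]-5,7-dimethoxychroman-4-ol (2,4-trans) | COc1cc2c(c(OC)c1Oc1ccc(-c3cc(=O)c4c(OCc5ccccc5)cc(OCc5ccccc5)cc4o3)cc1)[C@H](O)C[C@@H](c1ccc(OCc3ccccc3)cc1)O2 | intermediate
21 | (S)-6-[4-(5,7-bis(benzyloxy)-4-oxo-4H-chromen-2-yl)phenoxy]-2-[4-(benzyloxy)phenyl]-5,7-dimethoxychroman-4-one | COc1cc2c(c(OC)c1Oc1ccc(-c3cc(=O)c4c(OCc5ccccc5)cc(OCc5ccccc5)cc4o3)cc1)C(=O)C[C@@H](c1ccc(OCc3ccccc3)cc1)O2 | intermediate
22 | (S)-6-[4-(5,7-dihydroxy-4-oxo-4H-chromen-2-yl)phenoxy]-2-(4-hydroxyphenyl)-5,7-dimethoxychroman-4-one | COc1cc2c(c(OC)c1Oc1ccc(-c3cc(=O)c4c(O)cc(O)cc4o3)cc1)C(=O)C[C@@H](c1ccc(O)cc1)O2 | intermediate (not isolated)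
23 | (S)-6-[4-(5,7-dihydroxy-4-oxo-4H-chromen-2-yl)phenoxy]-5-hydroxy-2-(4-hydroxyphenyl)-7-methoxychroman-4-one | COc1cc2c(c(O)c1Oc1ccc(-c3cc(=O)c4c(O)cc(O)cc4o3)cc1)C(=O)C[C@@H](c1ccc(O)cc1)O2 | target

Total step count: 12.
Longest linear sequence: 11 steps (steps 1–3 and 5–12, from 1 to 23); the ring A branch from 9 runs through 9 steps (steps 4–12).

Steps most likely to fail

1. Step 10 (ring closure). The copper alkoxide may undergo β-hydride elimination with reduction of the C–Br bond, or the 1,3-diol may sequester the catalyst so that the electron-rich aryl bromide is not engaged. Fallback: ring C would be closed from the other side, by forming C2–O1 with inversion, in the enantiomeric carbinol series. The fallback sets out from diketone 16. Transfer hydrogenation with RuCl[(R,R)-TsDPEN](p-cymene) in HCO2H/Et3N should give (R)-1-{3-[4-(5,7-bis(benzyloxy)-4-oxo-4H-chromen-2-yl)phenoxy]-6-bromo-2,4-dimethoxyphenyl}-3-[4-(benzyloxy)phenyl]-3-hydroxypropan-1-one F1, and the chelation-controlled reduction of step 9 should give the (1S,3R)-syn-diol F2. Miyaura borylation of the C–Br bond (B2pin2, Pd(dppf)Cl2, KOAc, dioxane, 85 °C) should give the pinacol boronate F3, which would be oxidised without isolation (NaBO3·4H2O, THF/water, rt) to the phenol (1S,3R)-1-{3-[4-(5,7-bis(benzyloxy)-4-oxo-4H-chromen-2-yl)phenoxy]-6-hydroxy-2,4-dimethoxyphenyl}-3-[4-(benzyloxy)phenyl]propane-1,3-diol F4. Mitsunobu cyclisation (PPh3, DIAD, THF, 0 °C) should engage the unhindered carbinol with inversion, the doubly ortho-substituted C4 carbinol being too hindered to be activated, and give the (2S,4S)-flavan-4-ol F5. Dess–Martin oxidation of F5 comes back to the route at flavanone 21.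

2. Step 5 (diaryl ether). Substitution at C4' may be too slow, because the phenoxide is flanked by two methoxy groups and the fluoride is activated only through the chromone double bond, and base-induced opening of the chromone may compete at the temperature needed. Fallback: the ether would be made on the much more electrophilic 4-fluorobenzaldehyde and the flavone built afterwards. The fallback sets out from aldehyde 11. Acetalisation (ethylene glycol, p-TsOH, toluene, reflux with water removal) should give 4-bromo-3-(1,3-dioxolan-2-yl)-2,6-dimethoxyphenol F6. Substitution on 4 (K2CO3, DMF, 110 °C) should give 4-[4-bromo-3-(1,3-dioxolan-2-yl)-2,6-dimethoxyphenoxy]benzaldehyde F7. Claisen–Schmidt condensation with 3 (KOH, EtOH/THF) should give the chalcone F8, and I2/DMSO cyclisation the flavone acetal F9. Aqueous HCl in THF would then release the aldehyde and come back to the route at 12.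

3. Step 8 (transfer hydrogenation). Hydride transfer to the strongly enolised diketone may be slow, may occur at the wrong carbonyl, or may show poor facial selectivity. Fallback: the oxidation–reduction detour would be dropped. The fallback sets out from racemic aldol 15, whose only ketone is the unhindered 4-benzyloxyphenyl ketone, so no regiochemical question remains. Transfer hydrogenation with the same (S,S) catalyst should set the (S) centre under catalyst control in both enantiomers of 15 and give the syn-diol 19 together with its C1 epimer, the (1S,3S)-anti-diol F10. The syn component comes back to the route at 19. F10 would be cyclised under the conditions of step 10 to the (2S,4S)-flavan-4-ol F5, and Dess–Martin oxidation removes the C4 centre, so this component comes back at 21.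

Further compounds
F1 | step 10 | (R)-1-{3-[4-(5,7-bis(benzyloxy)-4-oxo-4H-chromen-2-yl)phenoxy]-6-bromo-2,4-dimethoxyphenyl}-3-[4-(benzyloxy)phenyl]-3-hydroxypropan-1-one | O=C(C[C@H](c1ccc(OCc2ccccc2)cc1)O)c1c(Br)cc(OC)c(Oc2ccc(-c3cc(=O)c4c(OCc5ccccc5)cc(OCc5ccccc5)cc4o3)cc2)c1OC
F2 | step 10 | (1S,3R)-1-{3-[4-(5,7-bis(benzyloxy)-4-oxo-4H-chromen-2-yl)phenoxy]-6-bromo-2,4-dimethoxyphenyl}-3-[4-(benzyloxy)phenyl]propane-1,3-diol | O[C@H](c1c(Br)cc(OC)c(Oc2ccc(-c3cc(=O)c4c(OCc5ccccc5)cc(OCc5ccccc5)cc4o3)cc2)c1OC)C[C@H](c1ccc(OCc2ccccc2)cc1)O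
F3 | step 10 | (1S,3R)-1-{3-[4-(5,7-bis(benzyloxy)-4-oxo-4H-chromen-2-yl)phenoxy]-2,4-dimethoxy-6-(4,4,5,5-tetramethyl-1,3,2-dioxaborolan-2-yl)phenyl}-3-[4-(benzyloxy)phenyl]propane-1,3-diol | O[C@H](c1c(B2OC(C)(C)C(C)(C)O2)cc(OC)c(Oc2ccc(-c3cc(=O)c4c(OCc5ccccc5)cc(OCc5ccccc5)cc4o3)cc2)c1OC)C[C@H](c1ccc(OCc2ccccc2)cc1)O
F4 | step 10 | (1S,3R)-1-{3-[4-(5,7-bis(benzyloxy)-4-oxo-4H-chromen-2-yl)phenoxy]-6-hydroxy-2,4-dimethoxyphenyl}-3-[4-(benzyloxy)phenyl]propane-1,3-diol | O[C@H](c1c(O)cc(OC)c(Oc2ccc(-c3cc(=O)c4c(OCc5ccccc5)cc(OCc5ccccc5)cc4o3)cc2)c1OC)C[C@H](c1ccc(OCc2ccccc2)cc1)O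
F5 | step 10 | (2S,4S)-6-[4-(5,7-bis(benzyloxy)-4-oxo-4H-chromen-2-yl)phenoxy]-2-[4-(benzyloxy)phenyl]-5,7-dimethoxychroman-4-ol | COc1cc2c(c(OC)c1Oc1ccc(-c3cc(=O)c4c(OCc5ccccc5)cc(OCc5ccccc5)cc4o3)cc1)[C@@H](O)C[C@@H](c1ccc(OCc3ccccc3)cc1)O2
F6 | step 5 | 4-bromo-3-(1,3-dioxolan-2-yl)-2,6-dimethoxyphenol | COc1cc(Br)c(C2OCCO2)c(OC)c1O
F7 | step 5 | 4-[4-bromo-3-(1,3-dioxolan-2-yl)-2,6-dimethoxyphenoxy]benzaldehyde | O=Cc1ccc(Oc2c(OC)cc(Br)c(C3OCCO3)c2OC)cc1
F8 | step 5 | (E)-1-[2,4-bis(benzyloxy)-6-hydroxyphenyl]-3-{4-[4-bromo-3-(1,3-dioxolan-2-yl)-2,6-dimethoxyphenoxy]phenyl}prop-2-en-1-one | O=C(/C=C/c1ccc(Oc2c(OC)cc(Br)c(C3OCCO3)c2OC)cc1)c1c(O)cc(OCc2ccccc2)cc1OCc1ccccc1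
F9 | step 5 | 5,7-bis(benzyloxy)-2-{4-[4-bromo-3-(1,3-dioxolan-2-yl)-2,6-dimethoxyphenoxy]phenyl}-4H-chromen-4-one | O=c1cc(-c2ccc(Oc3c(OC)cc(Br)c(C4OCCO4)c3OC)cc2)oc2cc(OCc3ccccc3)cc(OCc3ccccc3)c12
F10 | step 8 | (1S,3S)-1-{3-[4-(5,7-bis(benzyloxy)-4-oxo-4H-chromen-2-yl)phenoxy]-6-bromo-2,4-dimethoxyphenyl}-3-[4-(benzyloxy)phenyl]propane-1,3-diol (anti) | O[C@H](c1c(Br)cc(OC)c(Oc2ccc(-c3cc(=O)c4c(OCc5ccccc5)cc(OCc5ccccc5)cc4o3)cc2)c1OC)C[C@@H](c1ccc(OCc2ccccc2)cc1)O
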